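Delta, the flask with [enzyme] = 0.33 µM, is asked about at 3.0 h.

all flasks: solid substrate 22 mM

| flask | enzyme | remark | time |
|---|---|---|---|
| delta | 0.33 µM | the very flask that is asked about, followed so far |  |
| eta | 0.17 µM | run made earlier |  |
| flask | 0.33 µM |  | 3.0 h |

delta run (percent of the solid substrate charged)

| time / min | target / % | starting material / % | solid substrate / % | complex / % |
|---|---|---|---|---|
| 10.0 | 0.3 | 7.1 | 92.6 | 0.1 |
| 20.0 | 1.2 | 13.2 | 86.5 | 0.4 |
| 30.0 | 0.1 | 19.7 | 80.0 | 0.2 |
| 40.0 | 2.1 | 23.7 | 75.5 | 0 |
| 50.0 | 2.8 | 27.7 | 69.7 | 0.3 |

eta run (percent of the solid substrate charged)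

| time / h | target / % | starting material / % | solid substrate / % | complex / % |
|---|---|---|---|---|
| 0.250 | 0 | 11.1 | 89.0 | 0 |
| 0.833 | 1.2 | 28.7 | 69.6 | 0 |
| 1.33 | 3.0 | 39.6 | 57.8 | 0 |
| 2.00 | 5.1 | 49.6 | 44.5 | 0.5 |
| 3.00 | 7.7 | 58.7 | 33.4 | 0 |

(each reading ± 0.5 percentage points)

1. the species in which most of what was charged as solid substrate, at 3.0 h sits (starting material / target / complex)
2. the largest share itself, whichever of these holds it, in percent of the solid substrate charged

- at the start none of the solid substrate is in solution
- a reading or a percentage of target counts all its forms, free or not
- starting material means what is dissolved; the solid is not counted in it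

1. Turn the question round. In delta, complex reads near zero, within the scatter. Target can therefore hold most at 3.0 h by taking half of the dissolved material.

2. Solid substrate reads 69.7 % in delta at 50.0 min and 69.6 % in eta at 0.833 h, about the same. So eta's 33.4 % at 3.00 h stands in for delta, and this reckoning counts 66.6 % as dissolved.

3. Freeze the target's climb as apparent zero order. The frozen target rate, the fraction of the charge turned into target per hour, is delta's last target reading over its time: 0.0336 h⁻¹. It is a reading and carries the scatter.

4. The opposite outcome in delta needs 0.111 h⁻¹, which is 3.30 times the frozen rate. My reckoning gives target 10.1 % and starting material 56.5 %.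

The forecast says starting material, at 53 %. Its grounds are “Target formation scales roughly with enzyme”, so it puts target near 14 %, where my figure is 10.1 %, and its share lies below mine.

Delta gives starting material at 57.7 %, with target 10.1 % against the frozen rate's 10.1 %.

    starting material + enzyme ⇌ complex (K = 13.0 M⁻¹, k = 39000 M⁻¹ s⁻¹)
    complex ⇌ enzyme + target (K = 0.0150 M, k = 76000 h⁻¹)
    solid substrate ⇌ starting material, rate k3*(cs3 - [starting material]) while solid is left; crystals form when [starting material] > cs3 (solubility = 16.0 mM, k = 0.640 h⁻¹)
    crystals ⇌ target, rate k4*(cs4 - [target]) while solid is left; crystals form when [target] > cs4 (solubility = 1.90 mM, k = 9.00 h⁻¹)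

The forward turning of starting material + enzyme into complex, taken by itself with the other concentrations as charged, gives starting material a half-life of 0.90 min, short against 3.0 h. Yet starting material stays in delta because complex falls back to starting material + enzyme. The run without that step holds 0 % starting material instead of 57.7 %, so the answer turns, and in that run the forecast is wrong.

The neighbouring flask is the same charge read at 5.0 h, and there the frozen rate gives target 16.8 %. Computed, the neighbouring flask holds 18.3 % target, crystals counted in, beside 63.8 % starting material.

The runs are simulated from invented constants; noise was put on by code.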